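**Retrosynthetic overview**

1. Dihydropyranone (formed last): cut C4–C5 and O1–C2. The ring unit O1–C6=C5–C4=O is the O-alkylated enol of a 1,3-diketone: O1, C6 and C5 are the acetyl group on coumarin C3, and C4–C3–C2 is a butanoyl chain electrophilic at both ends. A 3-acetylcoumarin enol silane and (R)-3-(mesyloxy)butanoyl chloride (chiral pool, from tert-butyl (R)-3-hydroxybutanoate) therefore give the ring by C-acylation and SN2 O-alkylation, with inversion to (S).
2. Coumarin lactone ring: Knoevenagel condensation and lactonisation of ethyl acetoacetate with the salicylaldehyde, carried as its cyclic quinone methide (isochromenone).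
3. Benzene substituents: the side-chain hydroxyl serves twice as a tether. It first delivers CH2 to one ortho carbon (temporary isochroman, hydrogenolysed to the aryl methyl group), then the formyl carbon to the other.
4. Side chain: both stereocentres come from C2-symmetric (2R,3R)-2,3-epoxybutane, opened by a 3,5-bis(benzyloxy)phenyl Grignard reagent.
5. Ring order: temporary isochroman, temporary isochromenone, coumarin pyranone ring, dihydropyranone.

Key step: step 9

Remark: the given structure is read as (S) at C2 of the dihydropyranone and (2R,3R) in the 3-hydroxybutan-2-yl group (carbinol carbon R, benzylic carbon R); the quinone methide made in step 4 is assumed to equilibrate with its lactol and hydroxy-aldehyde forms in protic media.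

**Route**

Step 1
Reactants: 1 5-bromo-1,3-bis(benzyloxy)benzene; 2 (2R,3R)-2,3-dimethyloxirane
Product: 4 (2R,3R)-3-[3,5-bis(benzyloxy)phenyl]butan-2-ol, via Grignard reagent 3 (not isolated)
Conditions: Mg, THF, 65 °C; then CuI (10 mol %), 2 (1.5 equiv), THF, −30 → 0 °C; 1 M HCl
Reagents that add atoms: none
Why: Copper-catalysed SN2 opening of the epoxide by the aryl Grignard reagent inverts the attacked carbon and retains the other, and because the epoxide is C2-symmetric both carbons are equivalent, so the (2R,3R) epoxide should give only the (2R,3R) alcohol.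

Step 2
Reactants: 4 (2R,3R)-3-[3,5-bis(benzyloxy)phenyl]butan-2-ol
Product: 5 (3R,4R)-6,8-bis(benzyloxy)-3,4-dimethyl-3,4-dihydro-1H-isochromene
Conditions: CH2(OMe)2 (5 equiv), TMSOTf (0.2 equiv), CH2Cl2, −20 → 0 °C
Reagents that add atoms: dimethoxymethane, COCOC
Why: Oxa-Pictet–Spengler cyclisation, in which the oxocarbenium ion formed at the side-chain oxygen attacks the ring ortho to the side chain and para to a benzyloxy group (the two ortho positions are equivalent), without touching a stereocentre.

Step 3
Reactants: 5 (3R,4R)-6,8-bis(benzyloxy)-3,4-dimethyl-3,4-dihydro-1H-isochromene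
Product: 6 5-[(2R,3R)-3-hydroxybutan-2-yl]-4-methylbenzene-1,3-diol
Conditions: H2 (5 bar), 10% Pd/C, HCl (cat.), EtOH, 40 °C
Reagents that add atoms: none
Why: Catalytic hydrogenolysis should cleave both benzyl ethers and, helped by acid and by the ortho and para oxygen substituents, the cyclic benzylic C1–O2 bond, leaving the tether carbon as the aryl methyl group and releasing the secondary alcohol, while the all-carbon benzylic stereocentre is not a hydrogenolysis site.

Step 4
Reactants: 6 5-[(2R,3R)-3-hydroxybutan-2-yl]-4-methylbenzene-1,3-diol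
Product: 8 (3R,4R)-8-hydroxy-3,4,5-trimethyl-3,4-dihydro-6H-isochromen-6-one, via ethoxy acetal 7 (not isolated)
Conditions: HC(OEt)3 (4 equiv), TFA (0.2 equiv), CH2Cl2, 0 → 25 °C; evaporation
Reagents that add atoms: triethyl orthoformate, CCOC(OCC)OCC
Why: Orthoester exchange at the side-chain hydroxyl followed by intramolecular Friedel–Crafts attack of the dialkoxycarbenium ion (oxa-Pictet–Spengler-type formylation) should place the formyl carbon on the only ring carbon within reach of a six-membered transition state, and loss of ethanol gives the quinone methide as a masked salicylaldehyde with both stereocentres untouched.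

Step 5
Reactants: 8 (3R,4R)-8-hydroxy-3,4,5-trimethyl-3,4-dihydro-6H-isochromen-6-one; 9 ethyl 3-oxobutanoate
Product: 11 3-acetyl-7-hydroxy-5-[(2R,3R)-3-hydroxybutan-2-yl]-6-methyl-2H-chromen-2-one, via isochromanyl acetoacetate 10 (not isolated)
Conditions: piperidine (0.2 equiv), AcOH (0.2 equiv), EtOH, 78 °C
Reagents that add atoms: none
Why: Knoevenagel condensation with lactonisation, in which amine-catalysed addition of the acetoacetate to C1 of the quinone methide (the aldehyde carbon), β-elimination of the tethered alkoxide and irreversible lactonisation by the ortho phenol should give the 3-acetylcoumarin without forming or touching a stereocentre.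

Step 6
Reactants: 11 3-acetyl-7-hydroxy-5-[(2R,3R)-3-hydroxybutan-2-yl]-6-methyl-2H-chromen-2-one
Product: 13 7-[(tert-butyldimethylsilyl)oxy]-5-{(2R,3R)-3-[(tert-butyldimethylsilyl)oxy]butan-2-yl}-6-methyl-3-{1-[(trimethylsilyl)oxy]ethenyl}-2H-chromen-2-one, via bis-silyl ketone 12 (not isolated)
Conditions: TBSOTf (2.3 equiv), 2,6-lutidine (3 equiv), CH2Cl2, −78 → 0 °C; then Et3N (3 equiv), TMSOTf (1.3 equiv), 0 °C; pentane, cold aq. NaHCO3 wash, used crude
Reagents that add atoms: tert-butyldimethylsilyl trifluoromethanesulfonate, CC(C)(C)[Si](C)(C)OS(=O)(=O)C(F)(F)F; trimethylsilyl trifluoromethanesulfonate, C[Si](C)(C)OS(=O)(=O)C(F)(F)F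
Why: O-Silylation with a silyl triflate and a hindered pyridine base, then soft enolisation of the methyl ketone (silyl enol ether formation), should mask both hydroxyls and turn the acetyl group, the only enolisable position, into a carbon nucleophile that needs no base, with no stereocentre touched.

Step 7
Reactants: 14 tert-butyl (3R)-3-hydroxybutanoate
Product: 15 tert-butyl (3R)-3-[(methanesulfonyl)oxy]butanoate
Conditions: MsCl (1.2 equiv), Et3N (1.5 equiv), CH2Cl2, −10 °C
Reagents that add atoms: methanesulfonyl chloride, CS(=O)(=O)Cl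
Why: Sulfonylation at oxygen (mesylate formation) retains the configuration of the secondary carbinol carbon, and the low temperature should keep β-elimination to the crotonate negligible.

Step 8
Reactants: 15 tert-butyl (3R)-3-[(methanesulfonyl)oxy]butanoate
Product: 16 (3R)-3-[(methanesulfonyl)oxy]butanoyl chloride
Conditions: SOCl2 (5 equiv), CH2Cl2, 25 °C; evaporation
Reagents that add atoms: thionyl chloride, O=S(Cl)Cl
Why: tert-Butyl esters are converted directly into acid chlorides by SOCl2 (acid-mediated loss of the tert-butyl group, then chlorination of the acid), conditions under which the secondary mesylate and its configuration should persist.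

Step 9
Reactants: 13 7-[(tert-butyldimethylsilyl)oxy]-5-{(2R,3R)-3-[(tert-butyldimethylsilyl)oxy]butan-2-yl}-6-methyl-3-{1-[(trimethylsilyl)oxy]ethenyl}-2H-chromen-2-one; 16 (3R)-3-[(methanesulfonyl)oxy]butanoyl chloride
Product: 18 7-[(tert-butyldimethylsilyl)oxy]-5-{(2R,3R)-3-[(tert-butyldimethylsilyl)oxy]butan-2-yl}-6-methyl-3-[(2S)-2-methyl-4-oxo-3,4-dihydro-2H-pyran-6-yl]-2H-chromen-2-one, via diketone mesylate 17 (not isolated)
Conditions: ZnCl2 (0.2 equiv), CH2Cl2, −20 → 0 °C; evaporation; then K2CO3 (3 equiv), 18-crown-6 (0.1 equiv), MeCN, 0 → 25 °C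
Reagents that add atoms: none
Why: Proposed new method: the ZnCl2-activated acid chloride 16 acylates the terminal carbon of enol silane 13 (Mukaiyama-type C-acylation; no base is present, so the β-mesyloxy acyl unit cannot lose methanesulfonate by E1cB) to give 1,3-diketone 17, and carbonate then forms its monoanion, whose enolate oxygen on the coumarin side displaces the secondary mesylate in a 6-exo-tet SN2 closure. The closest known reactions are the Lewis acid-mediated acylation of silyl enol ethers with acid chlorides to 1,3-diketones and the intramolecular O-alkylation (Mitsunobu or sulfonate) of 3-hydroxy-1-(2-hydroxyphenyl)butan-1-ones to 2-methylchroman-4-ones with inversion; a 1,3-diketone enolate in place of the phenoxide has not been shown. The only new stereocentre comes from the chiral pool: the (R)-configured sulfonate carbon of 16 is inverted to the (S)-configured C2 of the dihydropyranone. Constitutional selectivity is built in, because C-alkylation or attack by the other diketone oxygen would require a four-membered ring. The step needs SN2 closure to outrun β-elimination, which would give a crotonyl diketone that closes without facial control; this is secured because the diketonate monoanion has no acidic hydrogen left beside the sulfonate-bearing carbon, the base is weak and heterogeneous, and the temperature stays at or below 25 °C.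

Step 10
Reactants: 18 7-[(tert-butyldimethylsilyl)oxy]-5-{(2R,3R)-3-[(tert-butyldimethylsilyl)oxy]butan-2-yl}-6-methyl-3-[(2S)-2-methyl-4-oxo-3,4-dihydro-2H-pyran-6-yl]-2H-chromen-2-one
Product: 19 7-hydroxy-5-[(2R,3R)-3-hydroxybutan-2-yl]-6-methyl-3-[(2S)-2-methyl-4-oxo-3,4-dihydro-2H-pyran-6-yl]-2H-chromen-2-one
Conditions: HF·pyridine, pyridine, THF, 0 → 25 °C
Reagents that add atoms: none
Why: Fluoride-mediated cleavage of the aryl and alkyl silyl ethers (desilylation) under buffered, weakly acidic conditions should free the phenol and the secondary alcohol without retro-oxa-Michael opening of the base-sensitive dihydropyranone, so no stereocentre is touched.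

**Compound list**

1 | 5-bromo-1,3-bis(benzyloxy)benzene | Brc1cc(OCc2ccccc2)cc(OCc2ccccc2)c1 | starting material
2 | (2R,3R)-2,3-dimethyloxirane | C[C@H]1O[C@@H]1C | starting material
3 | [3,5-bis(benzyloxy)phenyl]magnesium bromide | Br[Mg]c1cc(OCc2ccccc2)cc(OCc2ccccc2)c1 | intermediate
4 | (2R,3R)-3-[3,5-bis(benzyloxy)phenyl]butan-2-ol | C[C@@H](O)[C@H](C)c1cc(OCc2ccccc2)cc(OCc2ccccc2)c1 | intermediate
5 | (3R,4R)-6,8-bis(benzyloxy)-3,4-dimethyl-3,4-dihydro-1H-isochromene | C[C@H]1OCc2c(OCc3ccccc3)cc(OCc3ccccc3)cc2[C@H]1C | intermediate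
6 | 5-[(2R,3R)-3-hydroxybutan-2-yl]-4-methylbenzene-1,3-diol | Cc1c(O)cc(O)cc1[C@@H](C)[C@@H](C)O | intermediate
7 | (3R,4R)-1-ethoxy-3,4,5-trimethyl-3,4-dihydro-1H-isochromene-6,8-diol (both C1 epimers) | CCOC1O[C@H](C)[C@H](C)c2c(C)c(O)cc(O)c21 | intermediate
8 | (3R,4R)-8-hydroxy-3,4,5-trimethyl-3,4-dihydro-6H-isochromen-6-one | C[C@H]1OC=C2C(O)=CC(=O)C(C)=C2[C@H]1C | intermediate
9 | ethyl 3-oxobutanoate | CCOC(=O)CC(C)=O | starting material
10 | ethyl 2-[(3R,4R)-6,8-dihydroxy-3,4,5-trimethyl-3,4-dihydro-1H-isochromen-1-yl]-3-oxobutanoate (mixture at the two new centres) | CCOC(=O)C(C(C)=O)C1O[C@H](C)[C@H](C)c2c(C)c(O)cc(O)c21 | intermediate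
11 | 3-acetyl-7-hydroxy-5-[(2R,3R)-3-hydroxybutan-2-yl]-6-methyl-2H-chromen-2-one | CC(=O)c1cc2c(cc(O)c(C)c2[C@@H](C)[C@@H](C)O)oc1=O | intermediate
12 | 3-acetyl-7-[(tert-butyldimethylsilyl)oxy]-5-{(2R,3R)-3-[(tert-butyldimethylsilyl)oxy]butan-2-yl}-6-methyl-2H-chromen-2-one | CC(=O)c1cc2c(cc(O[Si](C)(C)C(C)(C)C)c(C)c2[C@@H](C)[C@@H](C)O[Si](C)(C)C(C)(C)C)oc1=O | intermediate
13 | 7-[(tert-butyldimethylsilyl)oxy]-5-{(2R,3R)-3-[(tert-butyldimethylsilyl)oxy]butan-2-yl}-6-methyl-3-{1-[(trimethylsilyl)oxy]ethenyl}-2H-chromen-2-one | C=C(O[Si](C)(C)C)c1cc2c(cc(O[Si](C)(C)C(C)(C)C)c(C)c2[C@@H](C)[C@@H](C)O[Si](C)(C)C(C)(C)C)oc1=O | intermediate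
14 | tert-butyl (3R)-3-hydroxybutanoate | C[C@@H](O)CC(=O)OC(C)(C)C | starting material
15 | tert-butyl (3R)-3-[(methanesulfonyl)oxy]butanoate | C[C@@H](OS(C)(=O)=O)CC(=O)OC(C)(C)C | intermediate
16 | (3R)-3-[(methanesulfonyl)oxy]butanoyl chloride | C[C@@H](OS(C)(=O)=O)CC(Cl)=O | intermediate
17 | (2R)-6-(7-[(tert-butyldimethylsilyl)oxy]-5-{(2R,3R)-3-[(tert-butyldimethylsilyl)oxy]butan-2-yl}-6-methyl-2-oxo-2H-chromen-3-yl)-4,6-dioxohexan-2-yl methanesulfonate | C[C@@H](OS(C)(=O)=O)CC(=O)CC(=O)c1cc2c(cc(O[Si](C)(C)C(C)(C)C)c(C)c2[C@@H](C)[C@@H](C)O[Si](C)(C)C(C)(C)C)oc1=O | intermediate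
18 | 7-[(tert-butyldimethylsilyl)oxy]-5-{(2R,3R)-3-[(tert-butyldimethylsilyl)oxy]butan-2-yl}-6-methyl-3-[(2S)-2-methyl-4-oxo-3,4-dihydro-2H-pyran-6-yl]-2H-chromen-2-one | C[C@H]1CC(=O)C=C(O1)c1cc2c(cc(O[Si](C)(C)C(C)(C)C)c(C)c2[C@@H](C)[C@@H](C)O[Si](C)(C)C(C)(C)C)oc1=O | intermediate
19 | 7-hydroxy-5-[(2R,3R)-3-hydroxybutan-2-yl]-6-methyl-3-[(2S)-2-methyl-4-oxo-3,4-dihydro-2H-pyran-6-yl]-2H-chromen-2-one | Cc1c(O)cc2oc(=O)c(C3=CC(=O)C[C@H](C)O3)cc2c1[C@@H](C)[C@@H](C)O | target

**Step count**

Total steps: 10. Longest linear sequence: 8 steps (steps 1 to 6, 9 and 10).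

**Steps most likely to fail**

Step 9. Configurational purity at the new stereocentre may be lost if methanesulfonate is eliminated faster than the diketonate closes, because ring closure would then run through oxa-Michael addition without facial control; O-acylation or protodesilylation of the enol silane may also lower conversion. The fallback uses known chemistry, sets out from 13 and rejoins the route at 19. Commercial (S)-3-hydroxybutanoic acid would be bis-silylated (TBSCl, imidazole, DMF) to tert-butyldimethylsilyl (3S)-3-[(tert-butyldimethylsilyl)oxy]butanoate F1 and converted with (COCl)2 and catalytic DMF into (3S)-3-[(tert-butyldimethylsilyl)oxy]butanoyl chloride F2. ZnCl2-mediated acylation of 13 with F2 should give the silyloxy diketone (5S)-1-(7-[(tert-butyldimethylsilyl)oxy]-5-{(2R,3R)-3-[(tert-butyldimethylsilyl)oxy]butan-2-yl}-6-methyl-2-oxo-2H-chromen-3-yl)-5-[(tert-butyldimethylsilyl)oxy]hexane-1,3-dione F3. Aqueous HF in MeCN followed by catalytic TsOH in CH2Cl2 should remove the three silyl groups and close the ring by hemiketalisation and dehydration. In this classical cyclodehydration the hydroxyl oxygen becomes the ring oxygen and the carbinol carbon keeps its (S) configuration, so 19 is reached directly.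

Step 5. The condensation may stall after conjugate addition if the tethered alkoxide recloses on C1 faster than the phenol lactonises, or the material may partition into oligomers. The fallback removes the free side-chain hydroxyl before the aldehyde is made; it sets out from 6 and rejoins the route at 13. Persilylation (TBSCl, imidazole, DMF) should give (2R,3R)-3-{3,5-bis[(tert-butyldimethylsilyl)oxy]-2-methylphenyl}butan-2-yl tert-butyldimethylsilyl ether F4. K2CO3 in MeOH should cleave only the two aryl silyl ethers to 5-{(2R,3R)-3-[(tert-butyldimethylsilyl)oxy]butan-2-yl}-4-methylbenzene-1,3-diol F5. Vilsmeier–Haack formylation (POCl3, DMF, MeCN, then water), expected para to the hydroxyl next to the methyl group as with orcinol, should give 2-{(2R,3R)-3-[(tert-butyldimethylsilyl)oxy]butan-2-yl}-4,6-dihydroxy-3-methylbenzaldehyde F6. Ordinary Knoevenagel condensation with 9 (piperidine, EtOH) should give 3-acetyl-5-{(2R,3R)-3-[(tert-butyldimethylsilyl)oxy]butan-2-yl}-7-hydroxy-6-methyl-2H-chromen-2-one F7. TBSOTf with 2,6-lutidine and then TMSOTf with Et3N lead through 12 to 13. The cost is that the regiochemistry of formylation is no longer enforced by a tether.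

Step 3. Hydrogenolysis may stop after O-debenzylation and leave the cyclic benzylic ether intact, or forcing conditions may start to saturate the ring. The fallback replaces surface hydrogenolysis of the ring C–O bond by ionic hydrogenation; it sets out from 5 and rejoins the route at 6. Et3SiH and TFA in CH2Cl2 at 0 °C should open the isochroman through the benzylic cation stabilised by the ortho and para oxygen substituents and reduce it to (2R,3R)-3-[3,5-bis(benzyloxy)-2-methylphenyl]butan-2-ol F8. Routine debenzylation (H2, 1 bar, 10% Pd/C, EtOAc) then gives 6.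

**Further compounds**

F1 | step 9 | tert-butyldimethylsilyl (3S)-3-[(tert-butyldimethylsilyl)oxy]butanoate | C[C@H](O[Si](C)(C)C(C)(C)C)CC(=O)O[Si](C)(C)C(C)(C)C
F2 | step 9 | (3S)-3-[(tert-butyldimethylsilyl)oxy]butanoyl chloride | C[C@H](O[Si](C)(C)C(C)(C)C)CC(Cl)=O
F3 | step 9 | (5S)-1-(7-[(tert-butyldimethylsilyl)oxy]-5-{(2R,3R)-3-[(tert-butyldimethylsilyl)oxy]butan-2-yl}-6-methyl-2-oxo-2H-chromen-3-yl)-5-[(tert-butyldimethylsilyl)oxy]hexane-1,3-dione | C[C@H](O[Si](C)(C)C(C)(C)C)CC(=O)CC(=O)c1cc2c(cc(O[Si](C)(C)C(C)(C)C)c(C)c2[C@@H](C)[C@@H](C)O[Si](C)(C)C(C)(C)C)oc1=O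
F4 | step 5 | (2R,3R)-3-{3,5-bis[(tert-butyldimethylsilyl)oxy]-2-methylphenyl}butan-2-yl tert-butyldimethylsilyl ether | Cc1c(O[Si](C)(C)C(C)(C)C)cc(O[Si](C)(C)C(C)(C)C)cc1[C@@H](C)[C@@H](C)O[Si](C)(C)C(C)(C)C
F5 | step 5 | 5-{(2R,3R)-3-[(tert-butyldimethylsilyl)oxy]butan-2-yl}-4-methylbenzene-1,3-diol | Cc1c(O)cc(O)cc1[C@@H](C)[C@@H](C)O[Si](C)(C)C(C)(C)C
F6 | step 5 | 2-{(2R,3R)-3-[(tert-butyldimethylsilyl)oxy]butan-2-yl}-4,6-dihydroxy-3-methylbenzaldehyde | Cc1c(O)cc(O)c(C=O)c1[C@@H](C)[C@@H](C)O[Si](C)(C)C(C)(C)C
F7 | step 5 | 3-acetyl-5-{(2R,3R)-3-[(tert-butyldimethylsilyl)oxy]butan-2-yl}-7-hydroxy-6-methyl-2H-chromen-2-one | CC(=O)c1cc2c(cc(O)c(C)c2[C@@H](C)[C@@H](C)O[Si](C)(C)C(C)(C)C)oc1=O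
F8 | step 3 | (2R,3R)-3-[3,5-bis(benzyloxy)-2-methylphenyl]butan-2-ol | Cc1c(OCc2ccccc2)cc(OCc2ccccc2)cc1[C@@H](C)[C@@H](C)O
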